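**Plan**
- Retrosynthesis: cut all 18 O–benzyl bonds; then the top C4–middle C8 interflavan bond; then the bottom 3-O-galloyl ester; then O1–C2 and C3–C4 of the middle unit together; last the middle C4–bottom C8 bond.
- Enabling feature: in the middle unit, phenolic O1 sits ortho to benzylic C4 on the phloroglucinol ring A, so O1–C8a–C4a–C4 is a latent o-quinone methide heterodiene. C2–C3 (2-aryl, 3-galloyloxy) is the Z-enol gallate of an arylacetaldehyde.
- Forward: epicatechin gives the bottom unit as an 8-lithio species, which adds to a ring A salicylaldehyde. The resulting carbinol is ionised to the o-quinone methide and ring C of the middle unit closes by oxa-[4+2] with the enol gallate.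
- Then: bottom gallate, Friedel–Crafts attachment of the top unit at middle C8, global hydrogenolysis.
- Stereochemistry: C2/C3 of the top and bottom units come from (−)-epicatechin. Middle C4 is set by a chiral phosphoric acid on the planar methide (both carbinol epimers converge); C3 and C2 are relayed in the same event (anti approach gives 3,4-trans, Z-alkene gives 2,3-cis). Top C4 arises by attack anti to 3-OH and 2-aryl (4β).

Key step: step 8

Abbreviations: Bn = benzyl, TBS = tert-butyldimethylsilyl; flavan numbering is used for each unit (top, middle, bottom).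

Assumption: the (R)-enantiomer of the phosphoric acid is taken as the one that exposes the required face of C4 of the methide; this sense of induction is not secured by close analogy, and the mirror-image acid would be used if the opposite face were favoured.

**Step 1**
Reactants: 1 (−)-epicatechin
Product: 2 5,7,3',4'-tetra-O-benzyl-(−)-epicatechin (2R,3R)
Conditions: BnBr (4.4 equiv), K2CO3, DMF, 0 °C → rt
Reagents that add atoms: benzyl bromide, BrCc1ccccc1
Why: Williamson etherification of the four phenols only, since carbonate does not deprotonate the secondary 3-OH, and C2/C3 are untouched.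

**Step 2**
Reactants: 2 5,7,3',4'-tetra-O-benzyl-(−)-epicatechin
Product: 3 8-bromo-5,7,3',4'-tetra-O-benzyl-(−)-epicatechin
Conditions: NBS (1.0 equiv), CH2Cl2, −78 °C → rt
Reagents that add atoms: N-bromosuccinimide, O=C1CCC(=O)N1Br
Why: Electrophilic aromatic bromination goes to C8, the ring A position flanked by ring O1 and one OBn, which is more reactive than C6 between two OBn groups.

**Step 3**
Reactants: 3 8-bromo-5,7,3',4'-tetra-O-benzyl-(−)-epicatechin
Product: 4 8-bromo-3-O-TBS-5,7,3',4'-tetra-O-benzyl-(−)-epicatechin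
Conditions: TBSCl, imidazole, DMF, rt
Reagents that add atoms: tert-butyldimethylsilyl chloride, CC(C)(C)[Si](C)(C)Cl
Why: Silylation masks the only acidic proton before halogen–lithium exchange and keeps the bottom 3-oxygen distinguishable for later galloylation.

**Step 4**
Reactants: 5 2,4,6-trihydroxybenzaldehyde
Product: 6 2,4-bis(benzyloxy)-6-hydroxybenzaldehyde
Conditions: BnBr (2.0 equiv), K2CO3, DMF, rt
Reagents that add atoms: benzyl bromide, BrCc1ccccc1
Why: Williamson etherification stops at the dibenzyl ether because the last ortho-hydroxyl is hydrogen-bonded to the formyl group, leaving free exactly the oxygen that becomes O1.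

**Step 5**
Reactants: 7 3,4-bis(benzyloxy)benzaldehyde
Product: 8 1,2-bis(benzyloxy)-4-ethynylbenzene
Conditions: dimethyl (1-diazo-2-oxopropyl)phosphonate, K2CO3, MeOH, rt
Reagents that add atoms: dimethyl (1-diazo-2-oxopropyl)phosphonate, COP(=O)(OC)C(=[N+]=[N-])C(C)=O
Why: Seyferth–Gilbert homologation in the Ohira–Bestmann variant converts the aldehyde to the terminal alkyne with one added carbon under mild base.

**Step 6**
Reactants: 8 1,2-bis(benzyloxy)-4-ethynylbenzene; 9 3,4,5-tris(benzyloxy)benzoic acid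
Product: 10 (Z)-2-[3,4-bis(benzyloxy)phenyl]ethenyl 3,4,5-tris(benzyloxy)benzoate
Conditions: [RuCl2(p-cymene)]2 (cat.), P(4-ClC6H4)3 (cat.), DMAP (cat.), toluene, 60 °C
Reagents that add atoms: none
Why: Ruthenium-catalysed anti-Markovnikov addition of a carboxylic acid to a terminal alkyne via a vinylidene complex should give the Z-enol ester, fixing the alkene geometry that later becomes the 2,3-cis relation.

**Step 7**
Reactants: 6 2,4-bis(benzyloxy)-6-hydroxybenzaldehyde; 4 8-bromo-3-O-TBS-5,7,3',4'-tetra-O-benzyl-(−)-epicatechin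
Product: 13 [2-hydroxy-4,6-bis(benzyloxy)phenyl][(2R,3R)-3-O-TBS-5,7,3',4'-tetra-O-benzyl-epicatechin-8-yl]methanol (both carbinol epimers), via sodium phenoxide 11 (not isolated), via aryllithium 12 (not isolated)
Conditions: 6, NaH, THF, 0 °C; separately 4, t-BuLi (2.0 equiv), THF, −78 °C; combine at −78 °C, then 0 °C; aq. NH4Cl
Reagents that add atoms: none
Why: Bromine–lithium exchange followed by 1,2-addition of the aryllithium to the aldehyde (the phenol being masked as its phenoxide) forms the middle C4–bottom C8 bond; the carbinol configuration is irrelevant because it is erased in step 8.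

**Step 8**
Reactants: 13 o-hydroxybenzhydrol (both epimers); 10 (Z)-enol gallate
Product: 15 5,7,3',4'-tetra-O-benzyl-epicatechin 3-O-(tri-O-benzylgallate)-(4β→8)-3-O-TBS-5,7,3',4'-tetra-O-benzyl-epicatechin, new unit (2R,3R,4R), via o-quinone methide 14 (not isolated)
Conditions: (R)-3,3'-bis(2,4,6-triisopropylphenyl)-1,1'-binaphthyl-2,2'-diyl hydrogen phosphate (10 mol %), 10 (3 equiv), 5 Å molecular sieves, toluene, 0 °C → rt
Reagents that add atoms: none
Why: Proposed new method: the phosphoric acid ionises both carbinol epimers of 13 to the same planar, hydrogen-bonded o-quinone methide 14 (O1=C8a–C4a=C4), so the step is stereoconvergent, and 14 then undergoes an inverse-electron-demand oxa-[4+2] cycloaddition with 10 in which the oxygen-bearing alkene carbon bonds to C4 and O1 bonds to the benzylic carbon that becomes C2. The closest known reaction type is the chiral Brønsted-acid-catalysed [4+2] cycloaddition of o-quinone methides generated from o-hydroxybenzhydrols with styrenes, enol ethers and enamides; an enol ester of an arylacetaldehyde has not been used as the 2π partner. Ring C closes as a six-membered ring by suprafacial addition across the alkene (concerted asynchronous; in the stepwise limit the gallate carbonyl bridges C2 as an acyloxonium ion and O1 opens it with inversion, which is again net syn), so the Z geometry becomes the 2,3-cis relation. C4 is set by the catalyst, whose phosphate holds O1 and shields one face of the methide carbon, and C3 is set relative to C4 because the leading C3–C4 bond forms with the acyloxy group turned away from the 2,6-disubstituted aryl on C4 (exo mode, 3,4-trans). The step needs regioselectivity, secured by the 4-benzyloxyphenyl group, which stabilises positive charge at C2 far better than the acyloxy group does at C3, and site selectivity for O1 over O5, secured by the benzyl ether on O5; excess 10 and the crowded methide should suppress Friedel–Crafts self-condensation.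

**Step 9**
Reactants: 15 protected dimer with bottom 3-O-TBS
Product: 16 5,7,3',4'-tetra-O-benzyl-epicatechin 3-O-(tri-O-benzylgallate)-(4β→8)-5,7,3',4'-tetra-O-benzyl-epicatechin (bottom 3-OH free)
Conditions: TBAF, AcOH, THF, rt
Reagents that add atoms: none
Why: Buffered fluoride desilylation frees the bottom 3-OH while the aryl ester, benzyl ethers and interflavan bond are inert.

**Step 10**
Reactants: 16 dimer with free bottom 3-OH; 9 3,4,5-tris(benzyloxy)benzoic acid
Product: 17 5,7,3',4'-tetra-O-benzyl-epicatechin 3-O-(tri-O-benzylgallate)-(4β→8)-5,7,3',4'-tetra-O-benzyl-epicatechin 3-O-(tri-O-benzylgallate)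
Conditions: DCC, DMAP, CH2Cl2, rt
Reagents that add atoms: none
Why: Steglich esterification acylates the single free secondary hydroxyl with retention at C3.

**Step 11**
Reactants: 2 5,7,3',4'-tetra-O-benzyl-(−)-epicatechin
Product: 18 (2R,3R,4S)-4-(2-ethoxyethoxy)-5,7,3',4'-tetra-O-benzyl-epicatechin (4β, 3,4-trans)
Conditions: DDQ, 2-ethoxyethanol, CH2Cl2, rt
Reagents that add atoms: 2-ethoxyethanol, CCOCCO
Why: DDQ abstracts hydride from benzylic C4, which is activated by the 5,7-dioxygenated ring A, and the alcohol traps the cation anti to the 3-OH; the C4 configuration is unimportant because the centre is ionised again in step 12.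

**Step 12**
Reactants: 17 protected digallate dimer; 18 C4-activated top unit
Product: 19 octadeca-O-benzyl epicatechin-(4β→8)-epicatechin 3-O-gallate-(4β→8)-epicatechin 3-O-gallate
Conditions: TMSOTf (cat.), CH2Cl2, −78 → −40 °C, 17 in excess
Reagents that add atoms: none
Why: Lewis-acid ionisation of the C4 acetal gives the flavan-4-yl cation, which undergoes Friedel–Crafts arylation at C8 of the upper unit of 17 (flanked by O1 and one OBn, the most nucleophilic site) anti to the 3-OH and 2-aryl groups, setting top C4 as 4β.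

**Step 13**
Reactants: 19 protected trimer
Product: 20 epicatechin-(4β→8)-epicatechin 3-O-gallate-(4β→8)-epicatechin 3-O-gallate (target)
Conditions: H2 (1 atm), Pd(OH)2/C, THF/MeOH/H2O, rt
Reagents that add atoms: none
Why: Hydrogenolysis cleaves all eighteen benzyl ethers under neutral conditions that leave the gallate esters, the interflavan bonds and all stereocentres intact.

**Compound list**
1 | (−)-epicatechin (2R,3R) | O[C@@H]1Cc2c(O)cc(O)cc2O[C@@H]1c1ccc(O)c(O)c1 | starting material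
2 | 5,7,3',4'-tetra-O-benzyl-(−)-epicatechin | O[C@@H]1Cc2c(OCc3ccccc3)cc(OCc3ccccc3)cc2O[C@@H]1c1ccc(OCc2ccccc2)c(OCc2ccccc2)c1 | intermediate
3 | 8-bromo-5,7,3',4'-tetra-O-benzyl-(−)-epicatechin | O[C@@H]1Cc2c(OCc3ccccc3)cc(OCc3ccccc3)c(Br)c2O[C@@H]1c1ccc(OCc2ccccc2)c(OCc2ccccc2)c1 | intermediate
4 | 8-bromo-3-O-TBS-5,7,3',4'-tetra-O-benzyl-(−)-epicatechin | CC(C)(C)[Si](C)(C)O[C@@H]1Cc2c(OCc3ccccc3)cc(OCc3ccccc3)c(Br)c2O[C@@H]1c1ccc(OCc2ccccc2)c(OCc2ccccc2)c1 | intermediate
5 | 2,4,6-trihydroxybenzaldehyde | O=Cc1c(O)cc(O)cc1O | starting material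
6 | 2,4-bis(benzyloxy)-6-hydroxybenzaldehyde | O=Cc1c(O)cc(OCc2ccccc2)cc1OCc1ccccc1 | intermediate
7 | 3,4-bis(benzyloxy)benzaldehyde | O=Cc1ccc(OCc2ccccc2)c(OCc2ccccc2)c1 | starting material
8 | 1,2-bis(benzyloxy)-4-ethynylbenzene | C#Cc1ccc(OCc2ccccc2)c(OCc2ccccc2)c1 | intermediate
9 | 3,4,5-tris(benzyloxy)benzoic acid | OC(=O)c1cc(OCc2ccccc2)c(OCc2ccccc2)c(OCc2ccccc2)c1 | starting material
10 | (Z)-2-[3,4-bis(benzyloxy)phenyl]ethenyl 3,4,5-tris(benzyloxy)benzoate | O=C(O/C=C\c1ccc(OCc2ccccc2)c(OCc2ccccc2)c1)c1cc(OCc2ccccc2)c(OCc2ccccc2)c(OCc2ccccc2)c1 | intermediate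
11 | sodium 3,5-bis(benzyloxy)-2-formylphenoxide | [Na+].[O-]c1cc(OCc2ccccc2)cc(OCc2ccccc2)c1C=O | intermediate
12 | 8-lithio-3-O-TBS-5,7,3',4'-tetra-O-benzyl-(−)-epicatechin | CC(C)(C)[Si](C)(C)O[C@@H]1Cc2c(OCc3ccccc3)cc(OCc3ccccc3)c([Li])c2O[C@@H]1c1ccc(OCc2ccccc2)c(OCc2ccccc2)c1 | intermediate
13 | [2-hydroxy-4,6-bis(benzyloxy)phenyl][(2R,3R)-3-O-TBS-5,7,3',4'-tetra-O-benzyl-epicatechin-8-yl]methanol, both carbinol epimers | CC(C)(C)[Si](C)(C)O[C@@H]1Cc2c(OCc3ccccc3)cc(OCc3ccccc3)c(C(O)c3c(O)cc(OCc4ccccc4)cc3OCc3ccccc3)c2O[C@@H]1c1ccc(OCc2ccccc2)c(OCc2ccccc2)c1 | intermediate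
14 | o-quinone methide: 3,5-bis(benzyloxy)-6-[(epicatechin-8-yl)methylidene]cyclohexa-2,4-dien-1-one carrying the protected bottom unit, alkene geometry not fixed | CC(C)(C)[Si](C)(C)O[C@@H]1Cc2c(OCc3ccccc3)cc(OCc3ccccc3)c(C=C3C(=O)C=C(OCc4ccccc4)C=C3OCc3ccccc3)c2O[C@@H]1c1ccc(OCc2ccccc2)c(OCc2ccccc2)c1 | intermediate
15 | tetra-O-benzyl-epicatechin 3-O-(tri-O-benzylgallate)-(4β→8)-3-O-TBS-tetra-O-benzyl-epicatechin; new unit 2R,3R,4R | O=C(O[C@@H]1[C@@H](c2c(OCc3ccccc3)cc(OCc3ccccc3)c3c2O[C@H](c2ccc(OCc4ccccc4)c(OCc4ccccc4)c2)[C@H](O[Si](C)(C)C(C)(C)C)C3)c2c(OCc3ccccc3)cc(OCc3ccccc3)cc2O[C@@H]1c1ccc(OCc2ccccc2)c(OCc2ccccc2)c1)c1cc(OCc2ccccc2)c(OCc2ccccc2)c(OCc2ccccc2)c1 | intermediate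
16 | tetra-O-benzyl-epicatechin 3-O-(tri-O-benzylgallate)-(4β→8)-tetra-O-benzyl-epicatechin, bottom 3-OH free | O=C(O[C@@H]1[C@@H](c2c(OCc3ccccc3)cc(OCc3ccccc3)c3c2O[C@H](c2ccc(OCc4ccccc4)c(OCc4ccccc4)c2)[C@H](O)C3)c2c(OCc3ccccc3)cc(OCc3ccccc3)cc2O[C@@H]1c1ccc(OCc2ccccc2)c(OCc2ccccc2)c1)c1cc(OCc2ccccc2)c(OCc2ccccc2)c(OCc2ccccc2)c1 | intermediate
17 | tetra-O-benzyl-epicatechin 3-O-(tri-O-benzylgallate)-(4β→8)-tetra-O-benzyl-epicatechin 3-O-(tri-O-benzylgallate) | O=C(O[C@@H]1[C@@H](c2c(OCc3ccccc3)cc(OCc3ccccc3)c3c2O[C@H](c2ccc(OCc4ccccc4)c(OCc4ccccc4)c2)[C@H](OC(=O)c2cc(OCc4ccccc4)c(OCc4ccccc4)c(OCc4ccccc4)c2)C3)c2c(OCc3ccccc3)cc(OCc3ccccc3)cc2O[C@@H]1c1ccc(OCc2ccccc2)c(OCc2ccccc2)c1)c1cc(OCc2ccccc2)c(OCc2ccccc2)c(OCc2ccccc2)c1 | intermediate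
18 | (2R,3R,4S)-4-(2-ethoxyethoxy)-5,7,3',4'-tetra-O-benzyl-epicatechin | CCOCCO[C@H]1c2c(OCc3ccccc3)cc(OCc3ccccc3)cc2O[C@H](c2ccc(OCc3ccccc3)c(OCc3ccccc3)c2)[C@@H]1O | intermediate
19 | octadeca-O-benzyl epicatechin-(4β→8)-epicatechin 3-O-gallate-(4β→8)-epicatechin 3-O-gallate | O=C(O[C@@H]1[C@@H](c2c(OCc3ccccc3)cc(OCc3ccccc3)c3c2O[C@H](c2ccc(OCc4ccccc4)c(OCc4ccccc4)c2)[C@H](OC(=O)c2cc(OCc4ccccc4)c(OCc4ccccc4)c(OCc4ccccc4)c2)C3)c2c(OCc3ccccc3)cc(OCc3ccccc3)c([C@H]3c4c(OCc5ccccc5)cc(OCc5ccccc5)cc4O[C@H](c4ccc(OCc5ccccc5)c(OCc5ccccc5)c4)[C@@H]3O)c2O[C@@H]1c1ccc(OCc2ccccc2)c(OCc2ccccc2)c1)c1cc(OCc2ccccc2)c(OCc2ccccc2)c(OCc2ccccc2)c1 | intermediate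
20 | epicatechin-(4β→8)-epicatechin 3-O-gallate-(4β→8)-epicatechin 3-O-gallate; top 2R,3R,4R, middle 2R,3R,4S, bottom 2R,3R | O=C(O[C@@H]1[C@@H](c2c(O)cc(O)c3c2O[C@H](c2ccc(O)c(O)c2)[C@H](OC(=O)c2cc(O)c(O)c(O)c2)C3)c2c(O)cc(O)c([C@H]3c4c(O)cc(O)cc4O[C@H](c4ccc(O)c(O)c4)[C@@H]3O)c2O[C@@H]1c1ccc(O)c(O)c1)c1cc(O)c(O)c(O)c1 | target

**Summary**
Total step count: 13. Longest linear sequence: 9 steps (1, 2, 3, 7, 8, 9, 10, 12, 13).

**Steps most likely to fail**

Step 8. The risks are poor facial selectivity at the methide carbon, an endo approach that would give the 3,4-cis isomer, loss of the Z-to-cis relay through a freely rotating benzylic cation, or addition too slow to outrun self-condensation of the electron-rich methide. The fallback builds the same dimer by established flavan-4-yl cation chemistry and sets out from 2 and 9. DCC/DMAP esterification gives 5,7,3',4'-tetra-O-benzyl-epicatechin 3-O-(tri-O-benzylgallate) F1. DDQ oxidation of part of this material in the presence of 2-ethoxyethanol gives its 4β-(2-ethoxyethoxy) derivative F2. TMSOTf-mediated Friedel–Crafts coupling of F2 with an excess of F1 in CH2Cl2 at −78 °C should proceed at C8 of F1 and anti to the participating 3-O-galloyl group. This gives 17 directly, where the route is rejoined; steps 4 to 10 are then not needed.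

Step 12. The risks are self-condensation of the activated top unit, further chain extension of the product through its own free C8, and attack at a C6 position of the dimer. The fallback uses a blocking group on the electrophile and sets out from 3. DDQ/2-ethoxyethanol gives 8-bromo-4β-(2-ethoxyethoxy)-5,7,3',4'-tetra-O-benzyl-epicatechin F3, which can no longer act as a nucleophile at C8. TMSOTf-mediated coupling of F3 with 17 gives the 8-bromo octadeca-O-benzyl trimer F4. Hydrogenolysis over Pd(OH)2/C with H2 and Et3N removes the bromine together with all benzyl groups, and the route is rejoined at 20.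

Step 7. The risks are sluggish addition of a 2,6-disubstituted aryllithium to a phenoxide-deactivated, doubly ortho-substituted aldehyde, and competing proton transfer. The fallback reverses the roles of the partners and sets out from 4. Bromine–lithium exchange and a DMF quench give 8-formyl-3-O-TBS-5,7,3',4'-tetra-O-benzyl-epicatechin F5. Phenylboronic-acid-templated ortho-hydroxyalkylation of commercial 3,5-bis(benzyloxy)phenol with F5 (PhB(OH)2, propionic acid cat., toluene, reflux with water removal) is ortho-specific and gives the 4-aryl-5,7-bis(benzyloxy)-2-phenyl-4H-1,3,2-benzodioxaborin F6. Transesterification with propane-1,3-diol releases the o-hydroxybenzhydrol, and the route is rejoined at 13.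

**Further compounds**
F1 | step 8 | 5,7,3',4'-tetra-O-benzyl-epicatechin 3-O-(tri-O-benzylgallate) | O=C(O[C@@H]1Cc2c(OCc3ccccc3)cc(OCc3ccccc3)cc2O[C@@H]1c1ccc(OCc2ccccc2)c(OCc2ccccc2)c1)c1cc(OCc2ccccc2)c(OCc2ccccc2)c(OCc2ccccc2)c1
F2 | step 8 | 4β-(2-ethoxyethoxy)-5,7,3',4'-tetra-O-benzyl-epicatechin 3-O-(tri-O-benzylgallate) | O=C(O[C@@H]1[C@@H](OCCOCC)c2c(OCc3ccccc3)cc(OCc3ccccc3)cc2O[C@@H]1c1ccc(OCc2ccccc2)c(OCc2ccccc2)c1)c1cc(OCc2ccccc2)c(OCc2ccccc2)c(OCc2ccccc2)c1
F3 | step 12 | 8-bromo-4β-(2-ethoxyethoxy)-5,7,3',4'-tetra-O-benzyl-epicatechin | CCOCCO[C@H]1c2c(OCc3ccccc3)cc(OCc3ccccc3)c(Br)c2O[C@H](c2ccc(OCc3ccccc3)c(OCc3ccccc3)c2)[C@@H]1O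
F4 | step 12 | octadeca-O-benzyl trimer with bromine at C8 of the top unit | O=C(O[C@@H]1[C@@H](c2c(OCc3ccccc3)cc(OCc3ccccc3)c3c2O[C@H](c2ccc(OCc4ccccc4)c(OCc4ccccc4)c2)[C@H](OC(=O)c2cc(OCc4ccccc4)c(OCc4ccccc4)c(OCc4ccccc4)c2)C3)c2c(OCc3ccccc3)cc(OCc3ccccc3)c([C@H]3c4c(OCc5ccccc5)cc(OCc5ccccc5)c(Br)c4O[C@H](c4ccc(OCc5ccccc5)c(OCc5ccccc5)c4)[C@@H]3O)c2O[C@@H]1c1ccc(OCc2ccccc2)c(OCc2ccccc2)c1)c1cc(OCc2ccccc2)c(OCc2ccccc2)c(OCc2ccccc2)c1
F5 | step 7 | 8-formyl-3-O-TBS-5,7,3',4'-tetra-O-benzyl-epicatechin | CC(C)(C)[Si](C)(C)O[C@@H]1Cc2c(OCc3ccccc3)cc(OCc3ccccc3)c(C=O)c2O[C@@H]1c1ccc(OCc2ccccc2)c(OCc2ccccc2)c1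
F6 | step 7 | 5,7-bis(benzyloxy)-2-phenyl-4-[(2R,3R)-3-O-TBS-5,7,3',4'-tetra-O-benzyl-epicatechin-8-yl]-4H-1,3,2-benzodioxaborin | CC(C)(C)[Si](C)(C)O[C@@H]1Cc2c(OCc3ccccc3)cc(OCc3ccccc3)c(C3OB(c4ccccc4)Oc4cc(OCc5ccccc5)cc(OCc5ccccc5)c34)c2O[C@@H]1c1ccc(OCc2ccccc2)c(OCc2ccccc2)c1
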